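The synthesis rests on disconnecting two adjacent carbons of the central ring B at once: B6, which carries the dioxin oxygen coming from position 5 of ring A, and B5, which carries C6 of ring C. Because these carbons are neighbours, a B5–B6 aryne can take the tethered 5-phenoxide of ring A at B6 and an iodine electrophile at B5 in a single operation. This closes the dibenzodioxin and leaves the handle for the furan annulation. The precursor is hydroquinone bis(aryl ether) 14 of rings E, A and B, with free hydroxyls at positions 2 and 5 of ring A, fluorine at B6 and a MOM ether at B4.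

Key step: step 9

Remark on labels: ring A is the outer dioxin ring and its carbons are always written out as "position n of ring A" (position 1 O-aryl to ring E, position 2 OH, position 3 H, position 4 OH, positions 5 and 6 the dioxin carbons). Ring B is the central ring (B1 dioxin carbon joined through O to position 6 of ring A, B2 OH, B3 H, B4 furan C–O carbon, B5 biaryl carbon, B6 dioxin carbon joined through O to position 5 of ring A). Ring C is the outer furan ring (C1 furan C–O carbon, C2 O-aryl to ring F, C3 OH, C4 H, C5 OH, C6 bonded to B5). E and F are the 3,5-dioxygenated phenyl rings.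

Assumption: 7, 21 and 22 are taken as commercial, the target has no stereocentre, and hydroquinone 14 is handled under argon and used at once.

Step 1
Reactants: 1 5-fluorovanillin (3-fluoro-4-hydroxy-5-methoxybenzaldehyde)
Product: 2 4-(benzyloxy)-3-fluoro-5-methoxybenzaldehyde
Conditions: BnBr, K2CO3, DMF, 60 °C
Reagents that add atoms: benzyl bromide, BrCc1ccccc1
Why: Williamson ether synthesis on the acidic phenol masks the future B1 oxygen as a benzyl ether, while the aldehyde and the aryl fluoride are inert to carbonate.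

Step 2
Reactants: 2 4-(benzyloxy)-3-fluoro-5-methoxybenzaldehyde
Product: 4 4-(benzyloxy)-3-fluoro-5-methoxyphenol, via aryl formate 3 (not isolated)
Conditions: mCPBA, CH2Cl2, 0 °C to rt; then K2CO3 (cat.), MeOH, rt
Reagents that add atoms: mCPBA (3-chloroperoxybenzoic acid), OOC(=O)c1cccc(Cl)c1
Why: Baeyer–Villiger oxidation in which the aryl group, made electron-rich by the para benzyloxy group, migrates in preference to hydride, after which methanolysis of the formate frees the future B4 phenol.

Step 3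
Reactants: 4 4-(benzyloxy)-3-fluoro-5-methoxyphenol
Product: 5 2-(benzyloxy)-1-fluoro-3-methoxy-5-(methoxymethoxy)benzene
Conditions: MOMCl, iPr2NEt, CH2Cl2, 0 °C to rt
Reagents that add atoms: chloromethyl methyl ether, COCCl
Why: O-alkylation of the phenol by the alpha-chloro ether (acetal formation) installs the MOM group that later directs lithiation to B5.

Step 4
Reactants: 5 2-(benzyloxy)-1-fluoro-3-methoxy-5-(methoxymethoxy)benzene
Product: 6 2-fluoro-6-methoxy-4-(methoxymethoxy)phenol (ring B phenol)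
Conditions: H2 (1 atm), Pd/C, EtOAc, rt
Reagents that add atoms: none
Why: Catalytic hydrogenolysis cleaves only the benzylic C–O bond, since the aryl fluoride and the MOM acetal are stable to hydrogen over palladium on carbon.

Step 5
Reactants: 6 2-fluoro-6-methoxy-4-(methoxymethoxy)phenol; 7 2,3-difluoro-6-methoxybenzaldehyde
Product: 8 3-fluoro-2-[2-fluoro-6-methoxy-4-(methoxymethoxy)phenoxy]-6-methoxybenzaldehyde
Conditions: K2CO3, DMF, 80 °C
Reagents that add atoms: none
Why: Nucleophilic aromatic substitution (SNAr) in which the phenoxide of 6 displaces the fluoride ortho to the formyl group (position 6 of ring A) through an aldehyde-stabilised Meisenheimer intermediate, whereas the meta fluoride (position 1 of ring A) and the unactivated B6–F stay in place.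

Step 6
Reactants: 8 3-fluoro-2-[2-fluoro-6-methoxy-4-(methoxymethoxy)phenoxy]-6-methoxybenzaldehyde
Product: 10 3-fluoro-2-[2-fluoro-6-methoxy-4-(methoxymethoxy)phenoxy]-6-methoxyphenol, via aryl formate 9 (not isolated)
Conditions: mCPBA, CH2Cl2, 0 °C to rt; then K2CO3 (cat.), MeOH, rt
Reagents that add atoms: mCPBA (3-chloroperoxybenzoic acid), OOC(=O)c1cccc(Cl)c1
Why: Baeyer–Villiger oxidation in which ring A, flanked by two oxygen substituents, migrates readily, and mild methanolysis then reveals the hydroxyl at position 5 of ring A without touching the MOM acetal.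

Step 7
Reactants: 10 3-fluoro-2-[2-fluoro-6-methoxy-4-(methoxymethoxy)phenoxy]-6-methoxyphenol
Product: 11 2-fluoro-3-[2-fluoro-6-methoxy-4-(methoxymethoxy)phenoxy]-5-methoxycyclohexa-2,5-diene-1,4-dione
Conditions: Fremy's salt K2[ON(SO3)2] (2.2 equiv), KH2PO4, H2O–acetone, rt
Reagents that add atoms: Fremy's salt (potassium nitrosodisulfonate), [K+].[K+].[O]N(S([O-])(=O)=O)S([O-])(=O)=O
Why: Teuber oxidation, in which Fremy's salt abstracts the phenolic hydrogen and a second equivalent delivers oxygen to the free para carbon (position 2 of ring A), gives the para-quinone while the non-phenolic ring B is untouched in the buffered medium.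

Step 8
Reactants: 11 2-fluoro-3-[2-fluoro-6-methoxy-4-(methoxymethoxy)phenoxy]-5-methoxycyclohexa-2,5-diene-1,4-dione; 12 3,5-dimethoxyphenol
Product: 14 2-(3,5-dimethoxyphenoxy)-3-[2-fluoro-6-methoxy-4-(methoxymethoxy)phenoxy]-5-methoxybenzene-1,4-diol, via bis(aryloxy)quinone 13 (not isolated)
Conditions: K2CO3 (1.1 equiv), DMF, −20 to 0 °C; then aq. Na2S2O4, EtOAc, rt, argon
Reagents that add atoms: none
Why: Addition–elimination on the fluoroquinone (vinylogous acyl substitution) occurs at position 1 of ring A, the only leaving-group carbon beta to the carbonyl at position 5, which unlike the carbonyl at position 2 is not deactivated by vinylogous donation from the 4-methoxy and 6-aryloxy groups, so fluoride is replaced without ether exchange and dithionite then reduces the quinone to the hydroquinone.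

Step 9
Reactants: 14 2-(3,5-dimethoxyphenoxy)-3-[2-fluoro-6-methoxy-4-(methoxymethoxy)phenoxy]-5-methoxybenzene-1,4-diol
Product: 18 6-(3,5-dimethoxyphenoxy)-1-iodo-4,9-dimethoxy-2-(methoxymethoxy)dibenzo[b,e][1,4]dioxin-7-ol, via trilithio fluoroarene 15 (not isolated), via B5–B6 aryne 16 (not isolated), via B5 aryllithium 17 (not isolated)
Conditions: LiTMP (3.3 equiv), THF (0.02 M), −78 °C; warm to −10 °C; ICH2CH2I (1.5 equiv), −78 °C to rt; aq. NH4Cl
Reagents that add atoms: 1,2-diiodoethane, ICCI
Why: Proposed new method: LiTMP first turns both phenols into lithium phenoxides and then removes B5–H, the most acidic ring proton because it lies between fluorine and the chelating MOM ether, to give 15, which on warming expels LiF and forms the B5–B6 aryne 16. The phenoxide at position 5 of ring A, held beside the aryne by the ether bridge from position 6 of ring A to B1, adds to B6 and closes the 1,4-dioxin ring in a six-membered exo-dig mode, whereas the phenoxide at position 2 of ring A cannot reach either aryne carbon. The resulting B5 aryllithium 17, flanked by the MOM oxygen and the new dioxin oxygen, is intercepted by 1,2-diiodoethane, which hands iodine to carbanions but neither oxidises nor ring-iodinates the remaining electron-rich phenoxide. The closest known reaction types are aryne generation from ortho-lithiated fluoroarenes, intramolecular capture of arynes by tethered oxygen nucleophiles and anionic aryne cyclisations finished by an electrophilic quench. No stereocentre is created. The step needs site-selective metalation at B5 over B3 and the ring E positions, which the fluorine and MOM pair secures, and C–O bond formation at B6 with lithium left on B5, which the tether alone dictates.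

Step 10
Reactants: 18 6-(3,5-dimethoxyphenoxy)-1-iodo-4,9-dimethoxy-2-(methoxymethoxy)dibenzo[b,e][1,4]dioxin-7-ol
Product: 19 6-(3,5-dimethoxyphenoxy)-1-iodo-4,7,9-trimethoxy-2-(methoxymethoxy)dibenzo[b,e][1,4]dioxin
Conditions: MeI, K2CO3, DMF, rt
Reagents that add atoms: iodomethane, CI
Why: Williamson methylation of the single free phenol (the hydroxyl at position 2 of ring A) removes the only competing nucleophile for the later copper-catalysed etherification and leaves the aryl iodide and the MOM acetal intact.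

Step 11
Reactants: 19 6-(3,5-dimethoxyphenoxy)-1-iodo-4,7,9-trimethoxy-2-(methoxymethoxy)dibenzo[b,e][1,4]dioxin
Product: 20 6-(3,5-dimethoxyphenoxy)-1-iodo-4,7,9-trimethoxydibenzo[b,e][1,4]dioxin-2-ol (B4–OH next to B5–I)
Conditions: HCl (cat.), MeOH–THF, 45 °C
Reagents that add atoms: none
Why: Acid-catalysed transacetalisation with methanol cleaves the MOM ether to uncover B4–OH, under conditions to which the aryl methyl ethers, the dioxin and the C–I bond are stable.

Step 12
Reactants: 21 5-bromovanillin (3-bromo-4-hydroxy-5-methoxybenzaldehyde); 22 (3,5-dimethoxyphenyl)boronic acid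
Product: 23 3-bromo-4-(3,5-dimethoxyphenoxy)-5-methoxybenzaldehyde
Conditions: Cu(OAc)2 (20 mol %), pyridine, 4 Å MS, CH2Cl2, O2 (1 atm), rt; excess 22
Reagents that add atoms: none
Why: Chan–Lam coupling, in which the aryl group passes from boron to divalent copper and the phenoxide couples with it by reductive elimination from trivalent copper, forms the C2–O–ring F ether at room temperature without touching the aryl bromide or the aldehyde.

Step 13
Reactants: 23 3-bromo-4-(3,5-dimethoxyphenoxy)-5-methoxybenzaldehyde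
Product: 25 3-bromo-4-(3,5-dimethoxyphenoxy)-5-methoxyphenol, via aryl formate 24 (not isolated)
Conditions: mCPBA, CH2Cl2, 0 °C to rt; then K2CO3 (cat.), MeOH, rt
Reagents that add atoms: mCPBA (3-chloroperoxybenzoic acid), OOC(=O)c1cccc(Cl)c1
Why: Baeyer–Villiger oxidation with migration of the aryl group bearing a para aryloxy donor converts the formyl carbon into the future C5 oxygen after methanolysis of the formate.

Step 14
Reactants: 25 3-bromo-4-(3,5-dimethoxyphenoxy)-5-methoxyphenol
Product: 26 1-bromo-2-(3,5-dimethoxyphenoxy)-3,5-dimethoxybenzene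
Conditions: MeI, K2CO3, DMF, rt
Reagents that add atoms: iodomethane, CI
Why: Williamson methylation of the only phenol completes the protected ring C–ring F unit with bromine at C1.

Step 15
Reactants: 26 1-bromo-2-(3,5-dimethoxyphenoxy)-3,5-dimethoxybenzene
Product: 29 [2-(3,5-dimethoxyphenoxy)-3,5-dimethoxyphenyl]boronic acid, via aryllithium 27 (not isolated), via lithium borate 28 (not isolated)
Conditions: n-BuLi, THF, −78 °C; B(OiPr)3, −78 °C to rt; aq. HCl
Reagents that add atoms: triisopropyl borate, CC(C)OB(OC(C)C)OC(C)C; water, O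
Why: Bromine–lithium exchange outruns any deprotonation at −78 °C, the aryllithium is captured by the borate as an ate complex and aqueous acid hydrolyses it to the boronic acid at C1.

Step 16
Reactants: 20 6-(3,5-dimethoxyphenoxy)-1-iodo-4,7,9-trimethoxydibenzo[b,e][1,4]dioxin-2-ol; 29 [2-(3,5-dimethoxyphenoxy)-3,5-dimethoxyphenyl]boronic acid
Product: 30 2-[2-(3,5-dimethoxyphenoxy)-3,5-dimethoxyphenoxy]-6-(3,5-dimethoxyphenoxy)-1-iodo-4,7,9-trimethoxydibenzo[b,e][1,4]dioxin (B4–O–C1 ether; B5–I)
Conditions: Cu(OAc)2 (30 mol %), pyridine, 4 Å MS, CH2Cl2, O2 (1 atm), rt; excess 29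
Reagents that add atoms: none
Why: Chan–Lam coupling joins B4–OH to C1 under oxidative copper conditions at room temperature, where the ortho C–I bond does not react, so the oxygen and its attachment point on ring C are fixed before the C–C bond is made.

Step 17
Reactants: 30 2-[2-(3,5-dimethoxyphenoxy)-3,5-dimethoxyphenoxy]-6-(3,5-dimethoxyphenoxy)-1-iodo-4,7,9-trimethoxydibenzo[b,e][1,4]dioxin
Product: 31 nona-O-methylphlorofucofuroeckol A (all nine hydroxyl groups of the target as methyl ethers)
Conditions: Pd(OAc)2 (10 mol %), PCy3·HBF4 (20 mol %), K2CO3, DMA, 130 °C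
Reagents that add atoms: none
Why: Intramolecular direct arylation (palladium-catalysed C–H arylation) closes the five-membered furan ring by oxidative addition of zerovalent palladium into B5–I, carbonate-assisted palladation of C6–H, the only C–H ortho to the ether oxygen on ring C, and reductive elimination.

Step 18
Reactants: 31 nona-O-methylphlorofucofuroeckol A
Product: 32 phlorofucofuroeckol A
Conditions: BBr3 (excess), CH2Cl2, −78 °C to rt; then H2O
Reagents that add atoms: none
Why: Lewis-acid ether cleavage, in which BBr3 coordinates each methoxy oxygen and bromide removes the methyl group by SN2, demethylates all nine aryl methyl ethers while the diaryl ether, dioxin and furan C–O bonds, which lack an sp3 carbon, persist.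

Compound list
1 | 5-fluorovanillin (3-fluoro-4-hydroxy-5-methoxybenzaldehyde) | COc1cc(C=O)cc(F)c1O | starting material
2 | 4-(benzyloxy)-3-fluoro-5-methoxybenzaldehyde | COc1cc(C=O)cc(F)c1OCc1ccccc1 | intermediate
3 | 4-(benzyloxy)-3-fluoro-5-methoxyphenyl formate | COc1cc(OC=O)cc(F)c1OCc1ccccc1 | intermediate
4 | 4-(benzyloxy)-3-fluoro-5-methoxyphenol | COc1cc(O)cc(F)c1OCc1ccccc1 | intermediate
5 | 2-(benzyloxy)-1-fluoro-3-methoxy-5-(methoxymethoxy)benzene | COCOc1cc(F)c(OCc2ccccc2)c(OC)c1 | intermediate
6 | 2-fluoro-6-methoxy-4-(methoxymethoxy)phenol | COCOc1cc(F)c(O)c(OC)c1 | intermediate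
7 | 2,3-difluoro-6-methoxybenzaldehyde | COc1ccc(F)c(F)c1C=O | starting material
8 | 3-fluoro-2-[2-fluoro-6-methoxy-4-(methoxymethoxy)phenoxy]-6-methoxybenzaldehyde | COCOc1cc(F)c(Oc2c(F)ccc(OC)c2C=O)c(OC)c1 | intermediate
9 | 3-fluoro-2-[2-fluoro-6-methoxy-4-(methoxymethoxy)phenoxy]-6-methoxyphenyl formate | COCOc1cc(F)c(Oc2c(F)ccc(OC)c2OC=O)c(OC)c1 | intermediate
10 | 3-fluoro-2-[2-fluoro-6-methoxy-4-(methoxymethoxy)phenoxy]-6-methoxyphenol | COCOc1cc(F)c(Oc2c(F)ccc(OC)c2O)c(OC)c1 | intermediate
11 | 2-fluoro-3-[2-fluoro-6-methoxy-4-(methoxymethoxy)phenoxy]-5-methoxycyclohexa-2,5-diene-1,4-dione | COCOc1cc(F)c(OC2=C(F)C(=O)C=C(OC)C2=O)c(OC)c1 | intermediate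
12 | 3,5-dimethoxyphenol | COc1cc(O)cc(OC)c1 | starting material
13 | 2-(3,5-dimethoxyphenoxy)-3-[2-fluoro-6-methoxy-4-(methoxymethoxy)phenoxy]-5-methoxycyclohexa-2,5-diene-1,4-dione | COCOc1cc(F)c(OC2=C(Oc3cc(OC)cc(OC)c3)C(=O)C=C(OC)C2=O)c(OC)c1 | intermediate
14 | 2-(3,5-dimethoxyphenoxy)-3-[2-fluoro-6-methoxy-4-(methoxymethoxy)phenoxy]-5-methoxybenzene-1,4-diol | COc1cc(OC)cc(Oc2c(O)cc(OC)c(O)c2Oc2c(OC)cc(OCOC)cc2F)c1 | intermediate
15 | dilithium bis(phenoxide) of 14 lithiated at B5 | COc1cc(OC)cc(Oc2c(O[Li])cc(OC)c(O[Li])c2Oc2c(OC)cc(OCOC)c([Li])c2F)c1 | intermediate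
16 | B5–B6 aryne derived from 15 by loss of LiF (dilithium bis(phenoxide)) | COc1cc(OC)cc(Oc2c(O[Li])cc(OC)c(O[Li])c2OC2=C(OC)C=C(OCOC)C#C2)c1 | intermediate
17 | lithium 6-(3,5-dimethoxyphenoxy)-1-lithio-4,9-dimethoxy-2-(methoxymethoxy)dibenzo[b,e][1,4]dioxin-7-olate (B5 aryllithium) | COc1cc(OC)cc(Oc2c(O[Li])cc(OC)c3c2Oc2c(OC)cc(OCOC)c([Li])c2O3)c1 | intermediate
18 | 6-(3,5-dimethoxyphenoxy)-1-iodo-4,9-dimethoxy-2-(methoxymethoxy)dibenzo[b,e][1,4]dioxin-7-ol | COc1cc(OC)cc(Oc2c(O)cc(OC)c3c2Oc2c(OC)cc(OCOC)c(I)c2O3)c1 | intermediate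
19 | 6-(3,5-dimethoxyphenoxy)-1-iodo-4,7,9-trimethoxy-2-(methoxymethoxy)dibenzo[b,e][1,4]dioxin | COc1cc(OC)cc(Oc2c(OC)cc(OC)c3c2Oc2c(OC)cc(OCOC)c(I)c2O3)c1 | intermediate
20 | 6-(3,5-dimethoxyphenoxy)-1-iodo-4,7,9-trimethoxydibenzo[b,e][1,4]dioxin-2-ol | COc1cc(OC)cc(Oc2c(OC)cc(OC)c3c2Oc2c(OC)cc(O)c(I)c2O3)c1 | intermediate
21 | 5-bromovanillin (3-bromo-4-hydroxy-5-methoxybenzaldehyde) | COc1cc(C=O)cc(Br)c1O | starting material
22 | (3,5-dimethoxyphenyl)boronic acid | COc1cc(OC)cc(B(O)O)c1 | starting material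
23 | 3-bromo-4-(3,5-dimethoxyphenoxy)-5-methoxybenzaldehyde | COc1cc(OC)cc(Oc2c(OC)cc(C=O)cc2Br)c1 | intermediate
24 | 3-bromo-4-(3,5-dimethoxyphenoxy)-5-methoxyphenyl formate | COc1cc(OC)cc(Oc2c(OC)cc(OC=O)cc2Br)c1 | intermediate
25 | 3-bromo-4-(3,5-dimethoxyphenoxy)-5-methoxyphenol | COc1cc(OC)cc(Oc2c(OC)cc(O)cc2Br)c1 | intermediate
26 | 1-bromo-2-(3,5-dimethoxyphenoxy)-3,5-dimethoxybenzene | COc1cc(OC)cc(Oc2c(OC)cc(OC)cc2Br)c1 | intermediate
27 | [2-(3,5-dimethoxyphenoxy)-3,5-dimethoxyphenyl]lithium | COc1cc(OC)cc(Oc2c(OC)cc(OC)cc2[Li])c1 | intermediate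
28 | lithium [2-(3,5-dimethoxyphenoxy)-3,5-dimethoxyphenyl]tri(propan-2-yloxy)borate | COc1cc(OC)cc(Oc2c(OC)cc(OC)cc2[B-](OC(C)C)(OC(C)C)OC(C)C)c1.[Li+] | intermediate
29 | [2-(3,5-dimethoxyphenoxy)-3,5-dimethoxyphenyl]boronic acid | COc1cc(OC)cc(Oc2c(OC)cc(OC)cc2B(O)O)c1 | intermediate
30 | 2-[2-(3,5-dimethoxyphenoxy)-3,5-dimethoxyphenoxy]-6-(3,5-dimethoxyphenoxy)-1-iodo-4,7,9-trimethoxydibenzo[b,e][1,4]dioxin | COc1cc(OC)cc(Oc2c(OC)cc(OC)c3c2Oc2c(OC)cc(Oc4cc(OC)cc(OC)c4Oc4cc(OC)cc(OC)c4)c(I)c2O3)c1 | intermediate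
31 | nona-O-methylphlorofucofuroeckol A | COc1cc(OC)cc(Oc2c(OC)cc(OC)c3c2Oc2c(OC)cc4oc5c(Oc6cc(OC)cc(OC)c6)c(OC)cc(OC)c5c4c2O3)c1 | intermediate
32 | phlorofucofuroeckol A | Oc1cc(O)cc(Oc2c(O)cc(O)c3c2Oc2c(O)cc4oc5c(Oc6cc(O)cc(O)c6)c(O)cc(O)c5c4c2O3)c1 | target

Total step count: 18.
Longest linear sequence: 14 steps (steps 1–11 and 16–18, from 5-fluorovanillin 1); the ring C–ring F boronic acid 29 is made in 4 steps (12–15) and joins at step 16.

Steps most likely to fail

1. Step 9 (proposed new method). Metalation may occur at B3 or on ring E instead of B5. The trianion may lose LiF sluggishly. The aryne may be captured by the amide base or by a phenoxide of another molecule. The B5 aryllithium may be protonated before it meets the iodine source. The fallback separates ring closure from iodination and uses only established reaction classes; it sets out from 14 and returns at 19. Hydroquinone 14 would be lithiated at B5 with LiTMP at −78 °C and quenched with DMF before any warming, giving 2-(3,5-dimethoxyphenoxy)-3-[2-fluoro-3-formyl-6-methoxy-4-(methoxymethoxy)phenoxy]-5-methoxybenzene-1,4-diol F1. With K2CO3 in DMF at 60–80 °C under argon, the phenoxide at position 5 of ring A would displace B6–F, now activated by the ortho formyl group, in an intramolecular SNAr that closes the dioxin and gives 6-(3,5-dimethoxyphenoxy)-7-hydroxy-4,9-dimethoxy-2-(methoxymethoxy)dibenzo[b,e][1,4]dioxine-1-carbaldehyde F2. Methylation of the remaining phenol at position 2 of ring A (MeI, K2CO3) gives 6-(3,5-dimethoxyphenoxy)-4,7,9-trimethoxy-2-(methoxymethoxy)dibenzo[b,e][1,4]dioxine-1-carbaldehyde F3. Pinnick oxidation (NaClO2, NaH2PO4, 2-methylbut-2-ene, t-BuOH–H2O) gives 6-(3,5-dimethoxyphenoxy)-4,7,9-trimethoxy-2-(methoxymethoxy)dibenzo[b,e][1,4]dioxine-1-carboxylic acid F4. Decarboxylative iodination of this acid, which is flanked by two oxygen substituents (I2, K3PO4, MeCN, 100 °C), delivers iodide 19.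

2. Step 16. Two ortho-substituted, electron-rich partners may transmetalate and couple slowly, so that protodeboronation or homocoupling of 29 and copper-mediated oxidation of the phenol overtake ether formation. The fallback builds the B4–O–C1 ether by SNAr and moves the copper coupling to an unhindered boronic acid; it sets out from 20 and returns at 30. Phenol 20 and purchased 2-fluoro-4,6-dimethoxybenzaldehyde (COc1cc(F)c(C=O)c(OC)c1) with Cs2CO3 in DMSO at 100 °C would give 2-{[6-(3,5-dimethoxyphenoxy)-1-iodo-4,7,9-trimethoxydibenzo[b,e][1,4]dioxin-2-yl]oxy}-4,6-dimethoxybenzaldehyde F5. Baeyer–Villiger oxidation with mCPBA gives 2-{[6-(3,5-dimethoxyphenoxy)-1-iodo-4,7,9-trimethoxydibenzo[b,e][1,4]dioxin-2-yl]oxy}-4,6-dimethoxyphenyl formate F6. Methanolysis (K2CO3, MeOH) gives 2-{[6-(3,5-dimethoxyphenoxy)-1-iodo-4,7,9-trimethoxydibenzo[b,e][1,4]dioxin-2-yl]oxy}-4,6-dimethoxyphenol F7. Chan–Lam coupling of this phenol with boronic acid 22 (Cu(OAc)2, pyridine, O2) installs ring F and gives 30.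

3. Step 17. Reductive loss of iodine may compete, or palladation may stall at the hindered C6–H that sits between two oxygen substituents. The fallback replaces the organopalladium pathway by a radical one; it sets out from 30 and returns at 31. Base-promoted homolytic aromatic substitution (KOtBu, 1,10-phenanthroline, mesitylene, 120 °C) would generate the B5 aryl radical, which adds to C6 to form the five-membered ring and rearomatises to 31; no new compound is formed on the way.

Further compounds
F1 | step 9 | 2-(3,5-dimethoxyphenoxy)-3-[2-fluoro-3-formyl-6-methoxy-4-(methoxymethoxy)phenoxy]-5-methoxybenzene-1,4-diol | COc1cc(OC)cc(Oc2c(O)cc(OC)c(O)c2Oc2c(OC)cc(OCOC)c(C=O)c2F)c1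
F2 | step 9 | 6-(3,5-dimethoxyphenoxy)-7-hydroxy-4,9-dimethoxy-2-(methoxymethoxy)dibenzo[b,e][1,4]dioxine-1-carbaldehyde | COc1cc(OC)cc(Oc2c(O)cc(OC)c3c2Oc2c(OC)cc(OCOC)c(C=O)c2O3)c1
F3 | step 9 | 6-(3,5-dimethoxyphenoxy)-4,7,9-trimethoxy-2-(methoxymethoxy)dibenzo[b,e][1,4]dioxine-1-carbaldehyde | COc1cc(OC)cc(Oc2c(OC)cc(OC)c3c2Oc2c(OC)cc(OCOC)c(C=O)c2O3)c1
F4 | step 9 | 6-(3,5-dimethoxyphenoxy)-4,7,9-trimethoxy-2-(methoxymethoxy)dibenzo[b,e][1,4]dioxine-1-carboxylic acid | COc1cc(OC)cc(Oc2c(OC)cc(OC)c3c2Oc2c(OC)cc(OCOC)c(C(=O)O)c2O3)c1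
F5 | step 16 | 2-{[6-(3,5-dimethoxyphenoxy)-1-iodo-4,7,9-trimethoxydibenzo[b,e][1,4]dioxin-2-yl]oxy}-4,6-dimethoxybenzaldehyde | COc1cc(OC)cc(Oc2c(OC)cc(OC)c3c2Oc2c(OC)cc(Oc4cc(OC)cc(OC)c4C=O)c(I)c2O3)c1
F6 | step 16 | 2-{[6-(3,5-dimethoxyphenoxy)-1-iodo-4,7,9-trimethoxydibenzo[b,e][1,4]dioxin-2-yl]oxy}-4,6-dimethoxyphenyl formate | COc1cc(OC)cc(Oc2c(OC)cc(OC)c3c2Oc2c(OC)cc(Oc4cc(OC)cc(OC)c4OC=O)c(I)c2O3)c1
F7 | step 16 | 2-{[6-(3,5-dimethoxyphenoxy)-1-iodo-4,7,9-trimethoxydibenzo[b,e][1,4]dioxin-2-yl]oxy}-4,6-dimethoxyphenol | COc1cc(OC)cc(Oc2c(OC)cc(OC)c3c2Oc2c(OC)cc(Oc4cc(OC)cc(OC)c4O)c(I)c2O3)c1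
F0 | step 17 | none | none
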